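The numbers of this flask come from no measurement; the run is a simulation.

I read the closed and dosed flasks at 20 min; the flow tank holds its contents that long on average, and I wanted the amount of intermediate A.

    substrate + second reagent → side product (k1 = 2.5 × 10⁻⁵ M⁻¹ s⁻¹)
    substrate + partner → intermediate A (k2 = 0.0029 M⁻¹ s⁻¹)
    target → over-reaction product (k3 = 4.2 × 10⁻⁶ s⁻¹)
    third reagent + intermediate B → target (k4 = 0.0048 M⁻¹ s⁻¹)
    second reagent + intermediate A → intermediate B (k5 = 3.8 × 10⁻⁴ M⁻¹ s⁻¹)

all flasks: second reagent 0.440 M; third reagent 0.440 M
- south-east: substrate 0.40 M; partner 0.240 M; time 20 min; everything together in a closed stirred flask, run for 20 min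
- north-west: substrate 0.40 M; partner 0.240 M (fed, over 16.0 min); time 20 min; a stirred flask in which partner is dosed at a steady rate over 16.0 min without added volume, worked up at 20 min
- north: substrate 0.40 M; partner 0.240 M; one stirred flow tank at steady state, fed with the mixture as stated, mean residence time 20 min
- north-east: substrate 0.40 M (fed, over 16.0 min); partner 0.240 M; time 20 min; a stirred flask in which substrate is dosed at a steady rate over 16.0 min without added volume, worked up at 20 min

- the set-up with the highest amount of intermediate A at the outlet or at the end, in percent of the substrate put in ("none" if the first two lie within 2 percentage points) (south-east / north-west / north / north-east / none)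
- amount of intermediate A at the outlet or at the end, in percent of the substrate put in, south-east
- amount of intermediate A at the outlet or at the end, in percent of the substrate put in, north-west
- amount of intermediate A at the outlet or at the end, in percent of the substrate put in, north
- amount of intermediate A at the outlet or at the end, in percent of the substrate put in, north-east

- the stated concentrations are those of everything mixed, before any reaction; amounts are the same in each set-up
- the feed brings no volume worth counting
- run time (south-east): 20 min

With the charges as mixed, substrate went to intermediate A faster than to side product by a factor of 63.3, so I integrated that one rate. Partner is the limiting reagent, 0.240 M against 0.40 M of substrate. With k = 0.0029 M⁻¹ s⁻¹, a closed flask forms, per substrate charged, partner·(E − 1)/(substrate·E − partner), where E = exp(k·(substrate − partner)·t).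

A dosed portion enters on average at the dosing time over 2. So I call the mean stay the reading time less that, 12.0 min, and put it in as t. In the tank, the level formed solves a quadratic in closed form.

I took second reagent as constant, which makes the loss of intermediate A pseudo-first-order at 0.0100 min⁻¹. What forms has an age of about t over 2, and the tank has its own factor, 1/(1 + loss·t).

| Flask | t | Formed | Survives | Intermediate A |
|---|---|---|---|---|
| south-east | 20 min | 39.0% | 0.905 | 35.3% |
| north-west | 12.0 min | 29.9% | 0.942 | 28.1% |
| north-east | 12.0 min | 29.9% | 0.942 | 28.1% |
| north | 20 min | 29.7% | 0.833 | 24.7% |

The top row forms more than the dosed rows, with a t of 20 min against 12.0 min. The two dosed rows are equal in my reckoning: substrate and partner enter my rate alike. The tank forms about as much as they do, but keeps less of it. My choice was south-east, ahead by 7.1 percentage points, more than the margin.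

The forecast chose south-east: 34.3% there, 26.5% in north-west, 24.8% in north, 26.4% in north-east. “Batch wins clearly.” My dosed figure stood above its north-west figure.

The simulation put south-east first at 34.5%, with north-west at 26.5%, north at 24.8% and north-east at 27.0%. In south-east the half-life of intermediate A by its step to intermediate B alone, with second reagent as charged, was 69 min, longer than the 20 min of the run. In north-west the mean stay of 12.0 min gave me 29.9% formed, and 28.7% of the substrate had taken that path. Read at 50 min, north-west had a mean stay of 42.0 min; the closed form gave 50.8% formed, and in that flask 50.3% of the substrate had taken that path.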